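**Strategy**

Everything rests on closing the pyran ring between C2 and C3 by an internal redox isomerisation. The precursor is an open-chain benzyl aryl ether: ring A carries an (E)-propenal arm (future C4 and C3, plus a removable formyl group) ortho to O1, and O1 carries the fully substituted ring B as its benzyl group. Under chiral secondary-amine catalysis one hydrogen of the O–CH2 group shifts as hydride to C4, and the resulting enamine attacks the oxocarbenium ion, forming C2–C3 and the C2 stereocentre in one operation. The step exploits the C2–H bond, flanked by O1 and by ring B with its para oxygen at C4′. Decarbonylation and deprotection follow.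

Key step: step 9

Numbering used below: flavan numbering (O1, C2, C3, C4, C4a, C5–C8, C8a; ring B C1′–C6′).

Assumption: catalyst 16 is taken to deliver the (2R,3R) series by the usual enamine face-shielding model; should the 2S series form, the commercial (2R,5R)-catalyst would be used with no other change.

**Route**

Step 1
Reactants: 1 5-bromovanillin (3-bromo-4-hydroxy-5-methoxybenzaldehyde); 2 bromine
Product: 3 5,6-dibromovanillin (2,3-dibromo-4-hydroxy-5-methoxybenzaldehyde)
Conditions: Br2 (1.3 equiv), Fe powder (cat.), AcOH, 25 → 60 °C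
Reagents that add atoms: bromine, BrBr
Why: Electrophilic aromatic bromination; the only open position para to an oxygen (the methoxy group) is C6, next to the existing bromine, so the second bromine should enter there.

Step 2
Reactants: 3 5,6-dibromovanillin
Product: 4 2,3-dibromo-4,5-dihydroxybenzaldehyde
Conditions: BBr3 (2.5 equiv), CH2Cl2, −78 °C → rt; then H2O
Reagents that add atoms: none
Why: Lewis-acid ether cleavage (boron-mediated demethylation); bromide attacks the methyl group of the boron-complexed aryl methyl ether, and aryl bromides and the aldehyde are inert.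

Step 3
Reactants: 4 2,3-dibromo-4,5-dihydroxybenzaldehyde; 5 tert-butyldimethylsilyl chloride
Product: 6 2,3-dibromo-4,5-bis(tert-butyldimethylsilyloxy)benzaldehyde
Conditions: TBSCl (2.5 equiv), imidazole (5 equiv), DMF, rt
Reagents that add atoms: tert-butyldimethylsilyl chloride, CC(C)(C)[Si](C)(C)Cl
Why: Imidazole-promoted silylation of both phenols; silyl ethers keep ring B electron-rich for the key step and can be removed at the end without acid.

Step 4
Reactants: 6 2,3-dibromo-4,5-bis(tert-butyldimethylsilyloxy)benzaldehyde; 7 tributyl(3-methylbut-2-en-1-yl)stannane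
Product: 8 4,5-bis(tert-butyldimethylsilyloxy)-2,3-bis(3-methylbut-2-en-1-yl)benzaldehyde
Conditions: 7 (3 equiv), Pd(PPh3)4 (10 mol %), toluene, 110 °C, argon
Reagents that add atoms: tributyl(3-methylbut-2-en-1-yl)stannane, CCCC[Sn](CCCC)(CCCC)CC=C(C)C
Why: Double Stille coupling; zerovalent palladium inserts into each C–Br bond, and after transmetalation reductive elimination at the less hindered allyl terminus should give the linear prenyl groups, with aldehyde and silyl ethers untouched.

Step 5
Reactants: 8 4,5-bis(tert-butyldimethylsilyloxy)-2,3-bis(3-methylbut-2-en-1-yl)benzaldehyde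
Product: 9 [4,5-bis(tert-butyldimethylsilyloxy)-2,3-bis(3-methylbut-2-en-1-yl)phenyl]methanol
Conditions: NaBH4, THF–EtOH, 0 °C
Reagents that add atoms: none
Why: Borohydride reduction of the aldehyde; isolated trisubstituted alkenes and aryl silyl ethers should survive at 0 °C.

Step 6
Reactants: 10 2,4-dihydroxybenzaldehyde; 11 pivaloyl chloride
Product: 12 4-formyl-3-hydroxyphenyl pivalate (2-hydroxy-4-pivaloyloxybenzaldehyde)
Conditions: PivCl (1.05 equiv), Et3N (1.1 equiv), CH2Cl2, 0 °C
Reagents that add atoms: pivaloyl chloride, CC(C)(C)C(=O)Cl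
Why: Selective O-acylation; the 2-hydroxyl is tied up in a hydrogen bond to the aldehyde, so one equivalent of acid chloride should acylate only the 4-hydroxyl, and the acyl group also stops this oxygen from donating into the later hydride acceptor.

Step 7
Reactants: 9 [4,5-bis(tert-butyldimethylsilyloxy)-2,3-bis(3-methylbut-2-en-1-yl)phenyl]methanol; 12 4-formyl-3-hydroxyphenyl pivalate
Product: 13 3-{[4,5-bis(tert-butyldimethylsilyloxy)-2,3-bis(3-methylbut-2-en-1-yl)phenyl]methoxy}-4-formylphenyl pivalate
Conditions: PPh3, DIAD, THF, 0 °C → rt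
Reagents that add atoms: none
Why: Mitsunobu etherification of the acidic salicylaldehyde hydroxyl with the primary benzylic alcohol; the neutral conditions spare pivalate, silyl ethers and prenyl groups.

Step 8
Reactants: 13 the benzyl aryl ether aldehyde; 14 (triphenylphosphoranylidene)acetaldehyde
Product: 15 3-{[4,5-bis(tert-butyldimethylsilyloxy)-2,3-bis(3-methylbut-2-en-1-yl)phenyl]methoxy}-4-[(E)-3-oxoprop-1-en-1-yl]phenyl pivalate
Conditions: 14 (1.3 equiv), toluene, 80 °C
Reagents that add atoms: (triphenylphosphoranylidene)acetaldehyde, O=CC=P(c1ccccc1)(c1ccccc1)c1ccccc1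
Why: Wittig olefination with a stabilised formyl ylide should give the (E)-enal; the aromatic aldehyde is more electrophilic than the product enal, which limits double homologation.

Step 9
Reactants: 15 the (E)-cinnamaldehyde benzyl ether
Product: 20 (2R,3R)-2-[4,5-bis(tert-butyldimethylsilyloxy)-2,3-bis(3-methylbut-2-en-1-yl)phenyl]-3-formylchroman-7-yl pivalate (2,3-trans), via iminium ion 17 (not isolated), via oxocarbenium enamine 18 (not isolated), via cyclized iminium ion 19 (not isolated)
Conditions: (2S,5S)-5-benzyl-2-tert-butyl-3-methylimidazolidin-4-one 16 (20 mol %), 2,4-dinitrobenzenesulfonic acid (20 mol %), ClCH2CH2Cl, 40 → 60 °C; chromatography to take the trans isomer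
Reagents that add atoms: none
Why: Condensation of the enal with the amine salt gives iminium ion 17, whose β-carbon (future C4) accepts a hydride in a suprafacial 1,5-shift from the O–CH2 group, the only C–H bonds held in a six-membered array with the acceptor; the resulting pair 18 collapses by attack of the enamine carbon (C3) on the oxocarbenium carbon (C2), and hydrolysis of iminium 19 releases the catalyst. The closest known reaction type is the amine-catalysed enantioselective 1,5-hydride transfer/cyclization of ortho-amino cinnamaldehydes and of ether-tethered enals, together with the Lewis-acid variant that converts benzyl aryl ethers carrying an ortho alkylidene 1,3-dicarbonyl group into 2-arylchromans. The pyran ring closes in a 6-(enolexo)-endo-trig mode onto the endocyclic C2=O1 oxocarbenium bond. C3 is set by the imidazolidinone, whose benzyl group shields one face of the (E)-enamine, and C2 is set relative to C3 by a chair-like transition state on the (E)-oxocarbenium ion with ring B pseudo-equatorial, which should give the 2,3-trans isomer. The step needs fast hydride donation, secured on the donor side by O1 and the para silyloxy group at C4′ and on the acceptor side by the non-donating 7-pivaloyloxy group, and it needs high kinetic trans selectivity, because C3 is erased later and the cis isomer would carry the opposite C2 configuration; the trans isomer is therefore separated before any epimerization at C3. Collapse of the ion pair in 18 is expected to outrun capture of the oxocarbenium ion by the neighbouring C2′ prenyl group.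

Step 10
Reactants: 20 the trans chroman-3-carbaldehyde
Product: 21 (2R)-2-[4,5-bis(tert-butyldimethylsilyloxy)-2,3-bis(3-methylbut-2-en-1-yl)phenyl]chroman-7-yl pivalate
Conditions: RhCl(PPh3)3 (1.1 equiv), toluene, 110 °C, argon
Reagents that add atoms: none
Why: Tsuji–Wilkinson decarbonylation; monovalent rhodium inserts into the formyl C–H bond, CO migrates to the metal and C–H reductive elimination replaces CHO by H without a carbanion at C3, so the C2–O1 bond should not be lost by β-elimination and C2 keeps its configuration.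

Step 11
Reactants: 21 the protected flavan
Product: 22 (+)-(2R)-kazinol I
Conditions: K2CO3 (0.5 equiv), degassed MeOH–THF, rt → 40 °C, argon; then aq. NH4Cl
Reagents that add atoms: none
Why: Base-catalysed methanolysis (transesterification of the aryl pivalate and cleavage of the aryl silyl ethers) should free the three phenols without acid, which could cyclise the C3′ prenyl group onto the C4′ hydroxyl; C2 is not touched.

**Compound list**

1 | 5-bromovanillin | O=Cc1cc(OC)c(O)c(Br)c1 | starting material
2 | bromine | BrBr | starting material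
3 | 5,6-dibromovanillin | O=Cc1cc(OC)c(O)c(Br)c1Br | intermediate
4 | 2,3-dibromo-4,5-dihydroxybenzaldehyde | O=Cc1cc(O)c(O)c(Br)c1Br | intermediate
5 | tert-butyldimethylsilyl chloride | CC(C)(C)[Si](C)(C)Cl | starting material
6 | 2,3-dibromo-4,5-bis(tert-butyldimethylsilyloxy)benzaldehyde | O=Cc1cc(O[Si](C)(C)C(C)(C)C)c(O[Si](C)(C)C(C)(C)C)c(Br)c1Br | intermediate
7 | tributyl(3-methylbut-2-en-1-yl)stannane | CCCC[Sn](CCCC)(CCCC)CC=C(C)C | starting material
8 | 4,5-bis(tert-butyldimethylsilyloxy)-2,3-bis(3-methylbut-2-en-1-yl)benzaldehyde | O=Cc1cc(O[Si](C)(C)C(C)(C)C)c(O[Si](C)(C)C(C)(C)C)c(CC=C(C)C)c1CC=C(C)C | intermediate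
9 | [4,5-bis(tert-butyldimethylsilyloxy)-2,3-bis(3-methylbut-2-en-1-yl)phenyl]methanol | OCc1cc(O[Si](C)(C)C(C)(C)C)c(O[Si](C)(C)C(C)(C)C)c(CC=C(C)C)c1CC=C(C)C | intermediate
10 | 2,4-dihydroxybenzaldehyde | O=Cc1ccc(O)cc1O | starting material
11 | pivaloyl chloride | CC(C)(C)C(=O)Cl | starting material
12 | 4-formyl-3-hydroxyphenyl pivalate | O=Cc1ccc(OC(=O)C(C)(C)C)cc1O | intermediate
13 | 3-{[4,5-bis(tert-butyldimethylsilyloxy)-2,3-bis(3-methylbut-2-en-1-yl)phenyl]methoxy}-4-formylphenyl pivalate | O=Cc1ccc(OC(=O)C(C)(C)C)cc1OCc1cc(O[Si](C)(C)C(C)(C)C)c(O[Si](C)(C)C(C)(C)C)c(CC=C(C)C)c1CC=C(C)C | intermediate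
14 | (triphenylphosphoranylidene)acetaldehyde | O=CC=P(c1ccccc1)(c1ccccc1)c1ccccc1 | starting material
15 | 3-{[4,5-bis(tert-butyldimethylsilyloxy)-2,3-bis(3-methylbut-2-en-1-yl)phenyl]methoxy}-4-[(E)-3-oxoprop-1-en-1-yl]phenyl pivalate | O=C/C=C/c1ccc(OC(=O)C(C)(C)C)cc1OCc1cc(O[Si](C)(C)C(C)(C)C)c(O[Si](C)(C)C(C)(C)C)c(CC=C(C)C)c1CC=C(C)C | intermediate
16 | (2S,5S)-5-benzyl-2-tert-butyl-3-methylimidazolidin-4-one (catalyst) | CN1[C@@H](C(C)(C)C)N[C@@H](Cc2ccccc2)C1=O | starting material
17 | iminium ion from 15 and 16 | CN1[C@@H](C(C)(C)C)[N+](=C/C=C/c2ccc(OC(=O)C(C)(C)C)cc2OCc2cc(O[Si](C)(C)C(C)(C)C)c(O[Si](C)(C)C(C)(C)C)c(CC=C(C)C)c2CC=C(C)C)[C@@H](Cc2ccccc2)C1=O | intermediate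
18 | oxocarbenium enamine formed by the 1,5-hydride shift | CN1[C@@H](C(C)(C)C)N(/C=C/Cc2ccc(OC(=O)C(C)(C)C)cc2[O+]=Cc2cc(O[Si](C)(C)C(C)(C)C)c(O[Si](C)(C)C(C)(C)C)c(CC=C(C)C)c2CC=C(C)C)[C@@H](Cc2ccccc2)C1=O | intermediate
19 | cyclized iminium ion (2,3-trans chroman) | CN1[C@@H](C(C)(C)C)[N+](=C[C@@H]2Cc3ccc(OC(=O)C(C)(C)C)cc3O[C@H]2c2cc(O[Si](C)(C)C(C)(C)C)c(O[Si](C)(C)C(C)(C)C)c(CC=C(C)C)c2CC=C(C)C)[C@@H](Cc2ccccc2)C1=O | intermediate
20 | (2R,3R)-2-[4,5-bis(tert-butyldimethylsilyloxy)-2,3-bis(3-methylbut-2-en-1-yl)phenyl]-3-formylchroman-7-yl pivalate | CC(C)=CCc1c([C@H]2[C@H](C=O)Cc3ccc(OC(=O)C(C)(C)C)cc3O2)cc(O[Si](C)(C)C(C)(C)C)c(O[Si](C)(C)C(C)(C)C)c1CC=C(C)C | intermediate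
21 | (2R)-2-[4,5-bis(tert-butyldimethylsilyloxy)-2,3-bis(3-methylbut-2-en-1-yl)phenyl]chroman-7-yl pivalate | CC(C)=CCc1c([C@H]2CCc3ccc(OC(=O)C(C)(C)C)cc3O2)cc(O[Si](C)(C)C(C)(C)C)c(O[Si](C)(C)C(C)(C)C)c1CC=C(C)C | intermediate
22 | (+)-(2R)-kazinol I | CC(C)=CCc1c([C@H]2CCc3ccc(O)cc3O2)cc(O)c(O)c1CC=C(C)C | target

**Count**

Total step count: 11.
Longest linear sequence: 10 steps (steps 1–5 and 7–11, from 5-bromovanillin); step 6 is the one-step side branch.

**Steps most likely to fail, with fallbacks**

Step 9. The aryl benzyl ether may donate hydride to the iminium ion too slowly. The C2 configuration may also be eroded, either by poor kinetic trans/cis selectivity in the ring closure or by reversible opening of the pyran ring through loss of the aryloxide from the product enamine. The fallback sets out from 13 and returns at 21. Aldehyde 13 would be condensed with Meldrum's acid (Knoevenagel, pyrrolidinium acetate cat., benzene, rt) to the benzylidene Meldrum's acid F1, a much stronger hydride acceptor. Sc(OTf)3 (10 mol %) in ClCH2CH2Cl at 60 °C should then trigger the same 1,5-hydride shift and 6-endo closure, in its known Lewis-acid form for benzyl aryl ethers, to give the racemic spiro dioxanedione F2, in which C3 is not stereogenic. Heating in DMF–water should open the dioxanedione and decarboxylate to the racemic chroman-3-carboxylic acid F3. Coupling with 2-mercaptopyridine N-oxide (DCC, CH2Cl2, dark) would give the Barton ester F4, and photolysis with t-BuSH should give the racemic protected flavan F5. Preparative HPLC on a chiral stationary phase would then deliver the 2R enantiomer, compound 21.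

Step 10. The alkylrhodium hydride formed after CO extrusion may undergo β-hydride elimination to chromenes, or the pyran ring may open thermally by loss of the aryloxide from C2 at the temperature the rhodium needs. The fallback sets out from 20 and returns at 21, and replaces the organometallic step by a radical one. Pinnick oxidation (NaClO2, NaH2PO4, 2-methyl-2-butene in large excess, t-BuOH–H2O, 0 °C) should give the (2R,3R)-chroman-3-carboxylic acid F6. Conversion into the Barton ester F7 (DCC, 2-mercaptopyridine N-oxide) and photolysis with t-BuSH should give 21; the C3 radical is reduced by the thiol and cannot expel the C2 oxygen, so C2 is expected to stay intact.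

Step 4. The second coupling at the crowded position next to the first prenyl group may stall, and allylic transposition at the transmetalation stage may give 1,1-dimethylallyl (reverse prenyl) groups. The fallback sets out from 6 and returns at 9, inverting the order of reduction and coupling and replacing tin by zinc. NaBH4 (THF–EtOH, 0 °C) would first give [2,3-dibromo-4,5-bis(tert-butyldimethylsilyloxy)phenyl]methanol F8. Negishi coupling with 3-methylbut-2-enylzinc bromide (4 equiv, Pd(OAc)2 and 2-dicyclohexylphosphino-2′,6′-bis(dimethylamino)biphenyl, THF, rt), in which the ligand enforces linear selectivity at room temperature, should then give alcohol 9.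

**Further compounds**

F1 | step 9 | 3-{[4,5-bis(tert-butyldimethylsilyloxy)-2,3-bis(3-methylbut-2-en-1-yl)phenyl]methoxy}-4-[(2,2-dimethyl-4,6-dioxo-1,3-dioxan-5-ylidene)methyl]phenyl pivalate | CC1(C)OC(=O)C(=Cc2ccc(OC(=O)C(C)(C)C)cc2OCc2cc(O[Si](C)(C)C(C)(C)C)c(O[Si](C)(C)C(C)(C)C)c(CC=C(C)C)c2CC=C(C)C)C(=O)O1
F2 | step 9 | racemic 2-aryl-7-pivaloyloxychroman spiro-fused at C3 to 2,2-dimethyl-1,3-dioxane-4,6-dione (aryl = 4,5-bis(tert-butyldimethylsilyloxy)-2,3-diprenylphenyl) | CC1(C)OC(=O)C2(Cc3ccc(OC(=O)C(C)(C)C)cc3OC2c2cc(O[Si](C)(C)C(C)(C)C)c(O[Si](C)(C)C(C)(C)C)c(CC=C(C)C)c2CC=C(C)C)C(=O)O1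
F3 | step 9 | racemic 2-[4,5-bis(tert-butyldimethylsilyloxy)-2,3-bis(3-methylbut-2-en-1-yl)phenyl]-7-pivaloyloxychroman-3-carboxylic acid | OC(=O)C1Cc2ccc(OC(=O)C(C)(C)C)cc2OC1c1cc(O[Si](C)(C)C(C)(C)C)c(O[Si](C)(C)C(C)(C)C)c(CC=C(C)C)c1CC=C(C)C
F4 | step 9 | racemic Barton ester (2-thioxopyridin-1(2H)-yl ester) of F3 | O=C(ON1C=CC=CC1=S)C1Cc2ccc(OC(=O)C(C)(C)C)cc2OC1c1cc(O[Si](C)(C)C(C)(C)C)c(O[Si](C)(C)C(C)(C)C)c(CC=C(C)C)c1CC=C(C)C
F5 | step 9 | racemic 2-[4,5-bis(tert-butyldimethylsilyloxy)-2,3-bis(3-methylbut-2-en-1-yl)phenyl]chroman-7-yl pivalate | CC(C)=CCc1c(C2CCc3ccc(OC(=O)C(C)(C)C)cc3O2)cc(O[Si](C)(C)C(C)(C)C)c(O[Si](C)(C)C(C)(C)C)c1CC=C(C)C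
F6 | step 10 | (2R,3R)-2-[4,5-bis(tert-butyldimethylsilyloxy)-2,3-bis(3-methylbut-2-en-1-yl)phenyl]-7-pivaloyloxychroman-3-carboxylic acid | CC(C)=CCc1c([C@H]2[C@H](C(=O)O)Cc3ccc(OC(=O)C(C)(C)C)cc3O2)cc(O[Si](C)(C)C(C)(C)C)c(O[Si](C)(C)C(C)(C)C)c1CC=C(C)C
F7 | step 10 | Barton ester (2-thioxopyridin-1(2H)-yl ester) of F6 | CC(C)=CCc1c([C@H]2[C@H](C(=O)ON3C=CC=CC3=S)Cc3ccc(OC(=O)C(C)(C)C)cc3O2)cc(O[Si](C)(C)C(C)(C)C)c(O[Si](C)(C)C(C)(C)C)c1CC=C(C)C
F8 | step 4 | [2,3-dibromo-4,5-bis(tert-butyldimethylsilyloxy)phenyl]methanol | OCc1cc(O[Si](C)(C)C(C)(C)C)c(O[Si](C)(C)C(C)(C)C)c(Br)c1Br
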